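**Retrosynthetic overview**
1. The angelate goes on last. It is installed by an invertive (Mitsunobu) esterification of the C8-epimeric alcohol.
2. The key cut is C7–C8. Reduction of an α-(bromomethyl)butenolide gives an allylchromium (a lactone homoenolate equivalent) in which the β-carbon C7 is nucleophilic. C7 adds to aldehyde C8, which closes the ten-membered ring, unveils the α-methylene lactone and sets C7 and C8.
3. The bromomethyl butenolide comes from esterification and ring-closing metathesis at the C6 carbinol. Aldehyde C8 comes from ozonolysis of a prenyl group.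
4. The furanone comes from C1–C2 acylation of a Z-enyne acetylide by a lactic acid dioxolanone, then amine-mediated cyclisation. C10 is set by self-regeneration of stereocentres and C6 by catalytic asymmetric vinylation.
5. Ring order: furanone (ring A), then butenolide (ring B), then the ten-membered carbocycle (ring C).

Assumption: the Z-enynol starting material (the industrial vitamin A six-carbon building block) is bought as the pure Z isomer. Atom labels are germacrane numbering: C1 ketone, C2=C3 furanone alkene, C4=C5 Z-alkene, C6 lactone carbinol, C7, C8 ester carbinol, C9 CH2, C10 quaternary carbon, C11=C13 methylene, C12 lactone carbonyl, C14 and C15 methyls.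

**Route**

Step 1
Reactants: 1 (S)-lactic acid; 2 pivalaldehyde
Product: 3 (2S,5S)-2-tert-butyl-5-methyl-1,3-dioxolan-4-one (cis)
Conditions: TsOH·H2O (cat.), pentane, reflux, Dean–Stark; cis isomer crystallised from pentane at −78 °C
Reagents that add atoms: pivalaldehyde 2, CC(C)(C)C=O
Why: Acid-catalysed acetalisation with azeotropic water removal (first stage of self-regeneration of stereocentres), in which the lactate stereocentre directs the new acetal carbon and the cis (2S,5S) isomer is obtained pure by crystallisation.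

Step 2
Reactants: 3 (2S,5S)-2-tert-butyl-5-methyl-1,3-dioxolan-4-one; 4 prenyl bromide
Product: 5 (2S,5R)-2-tert-butyl-5-methyl-5-(3-methylbut-2-en-1-yl)-1,3-dioxolan-4-one
Conditions: LiN(iPr)2 (1.05 equiv), THF, −78 °C; then 4, −78 → −20 °C
Reagents that add atoms: prenyl bromide 4, CC(C)=CCBr
Why: Diastereoselective enolate alkylation, in which the planar lithium enolate is attacked by the allylic bromide on the face opposite the tert-butyl group and the stereocentre is rebuilt as the quaternary 5R carbon (future C10, R).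

Step 3
Reactants: 6 (Z)-3-methylpent-2-en-4-yn-1-ol
Product: 7 (Z)-3-methylpent-2-en-4-ynal
Conditions: MnO2 (15 equiv), CH2Cl2, rt
Reagents that add atoms: none
Why: Heterogeneous, neutral MnO2 oxidation is selective for the allylic alcohol and neither isomerises the Z-alkene nor touches the alkyne.

Step 4
Reactants: 7 (Z)-3-methylpent-2-en-4-ynal; 8 vinylmagnesium bromide
Product: 9 (3S,4Z)-5-methylhepta-1,4-dien-6-yn-3-ol
Conditions: 8 (2.4 equiv), ZnCl2 (1.2 equiv), Et2O–THF, 0 °C, then 1,4-dioxane and filtration of the magnesium salts; (−)-MIB [(2S)-3-exo-morpholinoisoborneol, 10 mol %], toluene, −10 °C; 7; aq NH4Cl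
Reagents that add atoms: vinylmagnesium bromide 8, C=C[Mg]Br
Why: Amino-alcohol-catalysed asymmetric organozinc addition, in which the (−)-MIB–zinc complex delivers a vinyl group 1,2 to the Si face of the enal and sets the 3S carbinol (future C6).

Step 5
Reactants: 9 (3S,4Z)-5-methylhepta-1,4-dien-6-yn-3-ol; 5 (2S,5R)-2-tert-butyl-5-methyl-5-(3-methylbut-2-en-1-yl)-1,3-dioxolan-4-one
Product: 13 (2R)-2-methyl-2-(3-methylbut-2-en-1-yl)-5-[(2Z,4S)-4-(triethylsilyloxy)hexa-2,5-dien-2-yl]furan-3(2H)-one, via silyl ether 10 (not isolated), via hydroxy ynone 11 (not isolated), via enaminone 12 (not isolated)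
Conditions: n-BuLi (1.0 equiv), THF, −78 °C, then Et3SiCl (1.0 equiv), → 0 °C; n-BuLi (1.05 equiv), −78 °C; 5, −78 → −40 °C; AcOH (1.1 equiv), −78 °C → rt; Et2NH (2 equiv), rt; AcOH–H2O, rt
Reagents that add atoms: chlorotriethylsilane, CC[Si](Cl)(CC)CC
Why: Transient O-silylation stops the C6 oxygen from adding to the ynone (furan formation), the lithium acetylide is acylated only once by the activated dioxolanone because the tetrahedral adduct survives until the acid quench and then sheds pivalaldehyde, and Et2NH conjugate addition followed by acid-induced addition–elimination of the tertiary hydroxyl (the classical hydroxy-ynone to 3(2H)-furanone cyclisation) closes ring A without touching quaternary C10 or the Z-alkene.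

Step 6
Reactants: 13 (2R)-2-methyl-2-(3-methylbut-2-en-1-yl)-5-[(2Z,4S)-4-(triethylsilyloxy)hexa-2,5-dien-2-yl]furan-3(2H)-one
Product: 14 (2R)-5-[(2Z,4S)-4-hydroxyhexa-2,5-dien-2-yl]-2-methyl-2-(3-methylbut-2-en-1-yl)furan-3(2H)-one
Conditions: HF·pyridine, pyridine–THF, 0 °C
Reagents that add atoms: none
Why: Buffered fluoride cleaves only the Si–O bond, and the near-neutral medium avoids ionisation of the bis-allylic alcohol or its addition to the furanone.

Step 7
Reactants: 14 (2R)-5-[(2Z,4S)-4-hydroxyhexa-2,5-dien-2-yl]-2-methyl-2-(3-methylbut-2-en-1-yl)furan-3(2H)-one; 15 2-(bromomethyl)acrylic acid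
Product: 16 (3S,4Z)-5-[(5R)-5-methyl-5-(3-methylbut-2-en-1-yl)-4-oxo-4,5-dihydrofuran-2-yl]hexa-1,4-dien-3-yl 2-(bromomethyl)acrylate
Conditions: 15 (1.3 equiv), DCC (1.3 equiv), DMAP (5 mol %), CH2Cl2, −10 → 0 °C
Reagents that add atoms: 2-(bromomethyl)acrylic acid 15, C=C(CBr)C(=O)O
Why: Steglich esterification of the only free hydroxyl proceeds with retention at C6, and low temperature with little DMAP keeps the allylic bromide intact.

Step 8
Reactants: 16 (3S,4Z)-5-[(5R)-5-methyl-5-(3-methylbut-2-en-1-yl)-4-oxo-4,5-dihydrofuran-2-yl]hexa-1,4-dien-3-yl 2-(bromomethyl)acrylate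
Product: 17 (2R)-5-{(1Z)-1-[(2R)-4-(bromomethyl)-5-oxo-2,5-dihydrofuran-2-yl]prop-1-en-2-yl}-2-methyl-2-(3-methylbut-2-en-1-yl)furan-3(2H)-one
Conditions: second-generation Grubbs catalyst (5 mol %), 1,4-benzoquinone (10 mol %), CH2Cl2 (5 mM), reflux
Reagents that add atoms: none
Why: Ring-closing metathesis, in which the catalyst loads on the only monosubstituted alkene and closes the five-membered butenolide (ring B) on the acrylate while the prenyl and dienone alkenes are too hindered or too electron-poor to compete (C6 is unchanged in space; its descriptor becomes R by priority change).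

Step 9
Reactants: 17 (2R)-5-{(1Z)-1-[(2R)-4-(bromomethyl)-5-oxo-2,5-dihydrofuran-2-yl]prop-1-en-2-yl}-2-methyl-2-(3-methylbut-2-en-1-yl)furan-3(2H)-one
Product: 19 [(2R)-5-{(1Z)-1-[(2R)-4-(bromomethyl)-5-oxo-2,5-dihydrofuran-2-yl]prop-1-en-2-yl}-2-methyl-3-oxo-2,3-dihydrofuran-2-yl]acetaldehyde, via ozonide 18 (not isolated)
Conditions: O3 (1 equiv, Sudan Red 7B end point), CH2Cl2, −78 °C; Me2S, −78 °C → rt
Reagents that add atoms: ozone, [O-][O+]=O
Why: Chemoselective ozonolysis, in which the isolated trisubstituted prenyl alkene is by far the most electron-rich π bond, so one equivalent of ozone cleaves it alone and reductive work-up gives aldehyde C8.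

Step 10
Reactants: 19 [(2R)-5-{(1Z)-1-[(2R)-4-(bromomethyl)-5-oxo-2,5-dihydrofuran-2-yl]prop-1-en-2-yl}-2-methyl-3-oxo-2,3-dihydrofuran-2-yl]acetaldehyde
Product: 21 8-epi-8-deacyl-15-deoxybudlein A (tricyclic core bearing a free 8α-hydroxyl; 6R 7R 8S 10R), via allylchromium 20 (not isolated)
Conditions: CrCl2 (8 equiv), THF, 25 °C, 19 added by syringe pump over 12 h (final 2 mM); then H2O
Reagents that add atoms: none
Why: Proposed new method: two CrCl2 reduce the allylic C–Br bond so that the butenolide β-carbon C7, normally a Michael-acceptor site, becomes the γ-terminus of an allylchromium (a lactone homoenolate equivalent) that attacks the equally electrophilic aldehyde carbon C8 in an intramolecular Nozaki–Hiyama allylation, closing ring C and shifting the alkene to the exocyclic C11=C13 position; attack anti to the C6 alkenyl group sets 7R, the chair transition state of the ring-locked E-type allylmetal with both tether ends equatorial sets 8S (anti), and the in-plane C6–O bond cannot align for elimination; the closest known reactions are the intermolecular chromium- or zinc-mediated allylation of aldehydes with 3-(bromomethyl)furan-2(5H)-one and CrCl2 closures of ten-membered germacrane rings from allylic bromide aldehydes.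

Step 11
Reactants: 21 8-epi-8-deacyl-15-deoxybudlein A; 22 angelic acid
Product: 23 15-deoxybudlein A
Conditions: PPh3 (3 equiv) and DIAD (3 equiv) premixed, toluene, 0 °C; then 22 (3 equiv) and 21, 0 °C → rt
Reagents that add atoms: angelic acid 22, C/C=C(/C)C(=O)O
Why: Mitsunobu esterification, in which SN2 displacement of the oxyphosphonium by angelate inverts C8 from S to R, and the Z-geometry of the angelate is kept because the acid acts only as an O-nucleophile and is never activated as an acyl donor.

**Compound list**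
1 | (S)-lactic acid | C[C@H](O)C(=O)O | starting material
2 | pivalaldehyde | CC(C)(C)C=O | starting material
3 | (2S,5S)-2-tert-butyl-5-methyl-1,3-dioxolan-4-one | C[C@@H]1O[C@H](C(C)(C)C)OC1=O | intermediate
4 | prenyl bromide (1-bromo-3-methylbut-2-ene) | CC(C)=CCBr | starting material
5 | (2S,5R)-2-tert-butyl-5-methyl-5-(3-methylbut-2-en-1-yl)-1,3-dioxolan-4-one | C[C@]1(CC=C(C)C)O[C@H](C(C)(C)C)OC1=O | intermediate
6 | (Z)-3-methylpent-2-en-4-yn-1-ol | C#C/C(C)=C\CO | starting material
7 | (Z)-3-methylpent-2-en-4-ynal | C#C/C(C)=C\C=O | intermediate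
8 | vinylmagnesium bromide | C=C[Mg]Br | starting material
9 | (3S,4Z)-5-methylhepta-1,4-dien-6-yn-3-ol | O[C@@H](C=C)/C=C(/C)C#C | intermediate
10 | triethyl{[(3S,4Z)-5-methylhepta-1,4-dien-6-yn-3-yl]oxy}silane | CC[Si](CC)(CC)O[C@@H](C=C)/C=C(/C)C#C | intermediate
11 | (5R,9Z,11S)-5-hydroxy-2,5,9-trimethyl-11-(triethylsilyloxy)trideca-2,9,12-trien-7-yn-6-one | CC[Si](CC)(CC)O[C@@H](C=C)/C=C(/C)C#CC(=O)[C@@](C)(CC=C(C)C)O | intermediate
12 | (5R,9Z,11S)-8-(diethylamino)-5-hydroxy-2,5,9-trimethyl-11-(triethylsilyloxy)trideca-2,7,9,12-tetraen-6-one | CC[Si](CC)(CC)O[C@@H](C=C)/C=C(/C)C(N(CC)CC)=CC(=O)[C@@](C)(CC=C(C)C)O | intermediate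
13 | (2R)-2-methyl-2-(3-methylbut-2-en-1-yl)-5-[(2Z,4S)-4-(triethylsilyloxy)hexa-2,5-dien-2-yl]furan-3(2H)-one | CC[Si](CC)(CC)O[C@@H](C=C)/C=C(/C)C1=CC(=O)[C@@](C)(CC=C(C)C)O1 | intermediate
14 | (2R)-5-[(2Z,4S)-4-hydroxyhexa-2,5-dien-2-yl]-2-methyl-2-(3-methylbut-2-en-1-yl)furan-3(2H)-one | O[C@@H](C=C)/C=C(/C)C1=CC(=O)[C@@](C)(CC=C(C)C)O1 | intermediate
15 | 2-(bromomethyl)acrylic acid | C=C(CBr)C(=O)O | starting material
16 | (3S,4Z)-5-[(5R)-5-methyl-5-(3-methylbut-2-en-1-yl)-4-oxo-4,5-dihydrofuran-2-yl]hexa-1,4-dien-3-yl 2-(bromomethyl)acrylate | C=C(CBr)C(=O)O[C@@H](C=C)/C=C(/C)C1=CC(=O)[C@@](C)(CC=C(C)C)O1 | intermediate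
17 | (2R)-5-{(1Z)-1-[(2R)-4-(bromomethyl)-5-oxo-2,5-dihydrofuran-2-yl]prop-1-en-2-yl}-2-methyl-2-(3-methylbut-2-en-1-yl)furan-3(2H)-one | O=C1O[C@@H](C=C1CBr)/C=C(/C)C2=CC(=O)[C@@](C)(CC=C(C)C)O2 | intermediate
18 | secondary ozonide of 17 (5,5-dimethyl-1,2,4-trioxolan-3-ylmethyl group on C10; epimers at the ozonide carbon) | O=C1O[C@@H](C=C1CBr)/C=C(/C)C2=CC(=O)[C@@](C)(CC3OOC(C)(C)O3)O2 | intermediate
19 | [(2R)-5-{(1Z)-1-[(2R)-4-(bromomethyl)-5-oxo-2,5-dihydrofuran-2-yl]prop-1-en-2-yl}-2-methyl-3-oxo-2,3-dihydrofuran-2-yl]acetaldehyde | O=C1O[C@@H](C=C1CBr)/C=C(/C)C2=CC(=O)[C@@](C)(CC=O)O2 | intermediate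
20 | allylchromium dichloride from 19 (CrCl2 group on C13, trivalent chromium) | O=C1O[C@@H](C=C1C[Cr](Cl)Cl)/C=C(/C)C2=CC(=O)[C@@](C)(CC=O)O2 | intermediate
21 | 8-epi-8-deacyl-15-deoxybudlein A (6R,7R,8S,10R; free 8α-OH, trans 6,12-lactone, α-methylene) | C=C1C(=O)O[C@@H]2/C=C(/C)C3=CC(=O)[C@@](C)(C[C@H](O)[C@@H]12)O3 | intermediate
22 | angelic acid ((Z)-2-methylbut-2-enoic acid) | C/C=C(/C)C(=O)O | starting material
23 | 15-deoxybudlein A (6R,7R,8R,10R) | C=C1C(=O)O[C@@H]2/C=C(/C)C3=CC(=O)[C@@](C)(C[C@@H](OC(=O)/C(C)=C\C)[C@@H]12)O3 | target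

**Totals and risks**
Total step count: 11. Longest linear sequence: 9 steps (steps 3–11 from 6, or steps 1, 2 and 5–11 from 1).

Most likely to fail, first: step 10 (macrocyclisation). The risks are oligomerisation, protodebromination and translactonisation. The fallback sets out from 19 and comes back at 21. It replaces in-situ reductive metallation by a preformed, neutral allylboron homoenolate equivalent. Pd2(dba)3-catalysed borylation of the allylic bromide with bis(pinacolato)diboron gives the allylboronate aldehyde F1. In a separate operation F1 is closed at 1 mM by Sc(OTf)3-catalysed or thermal intramolecular allylboration. The same chair with the ring-locked E-type allyl unit should give 7R,8S. Hydrolysis of the borate then releases 21.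

Second: step 11 (Mitsunobu on a hindered ring alcohol next to an α-methylene lactone). The risks are elimination and phosphine addition. The fallback sets out from 21 and comes back at 23, and corrects C8 by redox instead of substitution.
- Buffered Dess–Martin oxidation gives the C8 ketone F2.
- NaBH4/CeCl3·7H2O in MeOH at −78 °C gives the 8R alcohol F3. Felkin–Anh attack anti to the C6–C7 bond pushes the oxygen to the β face.
- F3 is acylated with retention by the mixed anhydride of 22 and 2,4,6-trichlorobenzoyl chloride (Et3N, toluene, 80 °C, no DMAP) to give 23.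

Third: step 5 (single acylation of the acetylide by the hindered dioxolanone). The fallback sets out from 5 and comes back at 13, and changes the acyl donor. MeNH(OMe)·HCl with iPrMgCl opens 5 to the hydroxy Weinreb amide F4. After deprotonation of its hydroxyl with iPrMgCl, F4 takes up the lithium acetylide of 10 as a chelated adduct. This adduct releases 11 only on quench, and the same Et2NH and aqueous AcOH treatment leads to 13.

**Further compounds**
F1 | step 10 | [(2R)-2-methyl-3-oxo-5-{(1Z)-1-[(2R)-5-oxo-4-[(4,4,5,5-tetramethyl-1,3,2-dioxaborolan-2-yl)methyl]-2,5-dihydrofuran-2-yl]prop-1-en-2-yl}-2,3-dihydrofuran-2-yl]acetaldehyde | O=C1O[C@@H](C=C1CB3OC(C)(C)C(C)(C)O3)/C=C(/C)C2=CC(=O)[C@@](C)(CC=O)O2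
F2 | step 11 | 8-oxo-8-deacyloxy-15-deoxybudlein A (C8 ketone; 6R,7S,10R) | C=C1C(=O)O[C@@H]2/C=C(/C)C3=CC(=O)[C@@](C)(CC(=O)[C@@H]12)O3
F3 | step 11 | 8-deacyl-15-deoxybudlein A (8R alcohol; 6R,7R,8R,10R) | C=C1C(=O)O[C@@H]2/C=C(/C)C3=CC(=O)[C@@](C)(C[C@@H](O)[C@@H]12)O3
F4 | step 5 | (2R)-2-hydroxy-N-methoxy-N,2,5-trimethylhex-4-enamide | CON(C)C(=O)[C@@](C)(CC=C(C)C)O
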